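**Plan**

- Retrosynthesis: cut the C15–O ester bond (the C30 acid comes from two C15 halves), then C8–C17 (alkenyl triflate plus stannylmethanol), then C11–C12 (vinylogous Mukaiyama–Michael addition to a 9(11)-en-8-one). Ring A is then taken back to a cyclopentane by moving C5 from C4 back to C3, and the cyclopentane is opened at C3–C5 (benzoin) and C10–C1 (Michael).
- Forward: ring B is 2-methylcyclohexane-1,3-dione. A cyclopentane is fused on, then enlarged to ring A by insertion of the gem-dimethyl carbon C4. C11, the C12–C16 chain, C17 and the acyl chain follow.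
- Enabling feature: in ring A the quaternary C4 (two methyls) lies between C3H2 and the ring-fusion carbon C5. A C3(=O)–C4Me2–C5 unit is what a 1,2-shift of C5 from a C3 carbinol to an exocyclic Me2C radical or cation gives. C5 can be sp2 (C5=C6) during the shift, so it migrates as an alkenyl group and no ring-fusion configuration has to survive.
- Stereochemistry: C10 from a catalyst-controlled desymmetrising benzoin; C5 by hydrogenation anti to the C10 methyl; C9 by equilibration next to the C8 ketone; 13E from the vinylogous Michael step; the 7-ene from kinetic enolisation.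

Key step: step 6

Remark on the structure: the SMILES is the ent-labdane series, (5R,9S,10R), 13E; H-5 and H-9 are anti to the C10 methyl. Labdane numbering is used throughout.

Assumption: both antipodes of the aminoindanol-derived triazolium precatalyst are available; the one that leads to the (3aR,7aS) ketol 4 is used.

**Route**

Step 1
Reactants: 1 2-methylcyclohexane-1,3-dione; 2 acrolein
Product: 3 keto aldehyde 3-(1-methyl-2,6-dioxocyclohexyl)propanal
Conditions: H2O, rt
Reagents that add atoms: none
Why: Michael addition of the enolised 1,3-dione to acrolein should form the C10–C1 bond and the still prochiral quaternary C10.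

Step 2
Reactants: 3 keto aldehyde
Product: 4 cis-fused ketol (3aR,7aS)-7a-hydroxy-3a-methylhexahydro-1H-indene-1,4(2H)-dione
Conditions: aminoindanol-derived N-pentafluorophenyl triazolium tetrafluoroborate (10 mol %), Et3N (10 mol %), toluene, rt
Reagents that add atoms: none
Why: N-heterocyclic-carbene-catalysed intramolecular crossed benzoin reaction (5-exo-trig attack of the C3 acyl anion equivalent on one of the two enantiotopic ring ketones); the chiral carbene selects the ketone and so sets C10 (R), and the five-membered ring closure makes the fusion at the new carbinol C5 cis.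

Step 3
Reactants: 4 ketol
Product: 5 enedione (R)-3a-methyl-3,3a,5,6-tetrahydro-1H-indene-1,4(2H)-dione
Conditions: SOCl2, pyridine, CH2Cl2, 0 °C
Reagents that add atoms: none
Why: dehydration of the tertiary α-ketol by E2 elimination of its chlorosulfite; β-hydrogens exist only at C6 because C10 is quaternary, so only the C5=C6 enone should form.

Step 4
Reactants: 5 enedione
Product: 6 mono-ketal (R)-4,4-ethylenedioxy-3a-methyl-2,3,3a,4,5,6-hexahydro-1H-inden-1-one
Conditions: ethylene glycol, p-TsOH (cat.), benzene, reflux, water separator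
Reagents that add atoms: ethylene glycol, OCCO
Why: acid-catalysed ketalisation should take the saturated C9 ketone and leave the less electrophilic conjugated C3 carbonyl free, as in related bicyclic enediones.

Step 5
Reactants: 6 mono-ketal
Product: 7 dienyl carbinol (3aR)-4,4-ethylenedioxy-3a-methyl-1-(prop-1-en-2-yl)-2,3,3a,4,5,6-hexahydro-1H-inden-1-ol (both C3 epimers)
Conditions: isopropenylmagnesium bromide, LaCl3·2LiCl, THF, −78 °C to 0 °C; then water
Reagents that add atoms: isopropenylmagnesium bromide, C=C(C)[Mg]Br
Why: Grignard 1,2-addition to the enone carbonyl (the lanthanum salt suppresses enolisation and 1,4-addition); the C3 epimer mixture is of no consequence because C3 becomes a carbonyl carbon in step 6.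

Step 6
Reactants: 7 dienyl carbinol
Product: 8 ring-expanded ketone (R)-1,1-ethylenedioxy-5,5,8a-trimethyl-1,2,3,7,8,8a-hexahydronaphthalen-6(5H)-one (3-oxo, 5-ene, 9-ketal)
Conditions: [N,N'-bis(3,5-di-tert-butylsalicylidene)-1,2-cyclohexanediaminato]cobalt (C36H52CoN2O2, divalent cobalt, 5 mol %), N-fluoro-2,4,6-trimethylpyridinium triflate (1.2 equiv), PhSiH3 (1.2 equiv), acetone, 0 °C to rt
Reagents that add atoms: none
Why: A cobalt hydride, formed from the salen cobalt catalyst, the N-fluoropyridinium oxidant and PhSiH3, should transfer a hydrogen atom to the terminal CH2 of the isopropenyl group; the tertiary C4 radical, or the cation reached from it by oxidation with trivalent cobalt (radical-polar crossover), is attacked by the adjacent C5=C6 π bond, and the cyclopropylcarbinyl species reopens by cleavage of the old C3–C5 bond, so that C5 moves from C3 to C4 and C3 collapses to the ketone. The closest known reaction type is the hydrogen-atom-transfer-initiated semipinacol rearrangement of tertiary allylic alcohols, a relative of the acid-mediated pinacol ring enlargement of 1-(2-hydroxyprop-2-yl)cyclopentanols to 2,2-dimethylcyclohexanones. No ring is closed from an open chain: the cyclopentane is enlarged to ring A by a 1,2-alkenyl shift (3-exo closure, then reopening) that inserts the gem-dimethyl carbon C4 between C3 and C5. No stereocentre is formed (C4 carries two methyls, the C3 carbinol centre is destroyed, C10 is untouched), so both epimers of 7 should converge on 8. The step needs hydrogen-atom transfer to the 1,1-disubstituted isopropenyl group and not to the trisubstituted C5=C6 bond, which the lower substitution secures, and migration of C5 and not of C2H2, which is secured because only the alkenyl carbon can bridge through its π bond and because the C3 oxygen makes the shift ketone-forming and irreversible.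

Step 7
Reactants: 8 ring-expanded ketone
Product: 10 olefin ketal (R)-1,1-ethylenedioxy-5,5,8a-trimethyl-1,2,3,5,6,7,8,8a-octahydronaphthalene, via hydrazone 9 (not isolated)
Conditions: N2H4·H2O, KOH, diethylene glycol, 130 °C, then 200 °C
Reagents that add atoms: none
Why: Wolff–Kishner reduction removes the C3 carbonyl under base, to which the ketal and the isolated C5=C6 bond (C4 is quaternary, so no conjugation is possible) are stable.

Step 8
Reactants: 10 olefin ketal
Product: 12 trans-decalone (4aR,8aR)-5,5,8a-trimethyloctahydronaphthalen-1(2H)-one, via unsaturated ketone 11 (not isolated)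
Conditions: 1 M aq. HCl, EtOH, rt; then 10% Pd/C, H2 (3 atm), rt, same flask
Reagents that add atoms: water, O
Why: ketal hydrolysis, then heterogeneous hydrogenation in which H2 should add to C5=C6 from the face opposite the axial C10 methyl, setting C5 (R) and the trans ring fusion.

Step 9
Reactants: 12 trans-decalone
Product: 13 exocyclic alkene (4aR,8aR)-1,1,4a-trimethyl-5-methylidenedecahydronaphthalene
Conditions: Ph3PCH3Br, KOtBu, toluene, 100 °C
Reagents that add atoms: methyltriphenylphosphonium bromide, C[P+](c1ccccc1)(c1ccccc1)c1ccccc1.[Br-]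
Why: Wittig methylenation of the hindered C9 ketone with the ylide at elevated temperature introduces C11.

Step 10
Reactants: 13 exocyclic alkene
Product: 14 allylic alcohol (4aR,8aR)-5,5,8a-trimethyl-1-methylidenedecahydronaphthalen-2-ol (C8 epimers)
Conditions: SeO2 (0.5 equiv), t-BuOOH, CH2Cl2, rt
Reagents that add atoms: tert-butyl hydroperoxide, CC(C)(C)OO; selenium dioxide (oxygen carrier), O=[Se]=O
Why: SeO2 allylic oxidation (ene reaction, then [2,3]-sigmatropic shift) hydroxylates C8, the only allylic position that carries hydrogen, and keeps the exocyclic alkene.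

Step 11
Reactants: 14 allylic alcohol
Product: 15 exocyclic enone (4aR,8aR)-5,5,8a-trimethyl-1-methylideneoctahydronaphthalen-2(1H)-one
Conditions: 1,1,1-triacetoxy-1,1-dihydro-1,2-benziodoxol-3(1H)-one (DMP), NaHCO3, CH2Cl2, rt
Reagents that add atoms: none
Why: hypervalent-iodine oxidation of the allylic alcohol under non-acidic conditions gives the 9(11)-en-8-one, a 1,2-transposition of the original C9 carbonyl.

Step 12
Reactants: 16 methyl 3-methylbut-2-enoate
Product: 18 silyl dienol ether 1-methoxy-3-methyl-1-(trimethylsilyloxy)buta-1,3-diene, via lithium dienolate 17 (not isolated)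
Conditions: LiN(i-Pr)2, THF, −78 °C; then Me3SiCl
Reagents that add atoms: chlorotrimethylsilane, C[Si](C)(C)Cl
Why: γ-deprotonation to the extended enolate and O-silylation give the vinylogous silyl ketene acetal.

Step 13
Reactants: 15 exocyclic enone; 18 silyl dienol ether
Product: 20 keto enoate methyl (E)-3-methyl-5-[(1S,4aR,8aR)-5,5,8a-trimethyl-2-oxodecahydronaphthalen-1-yl]pent-2-enoate, via silyl enol ether 19 (not isolated)
Conditions: Sc(OTf)3 (5 mol %), CH2Cl2, −78 °C to −40 °C; then 1 M HCl, THF, rt
Reagents that add atoms: none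
Why: vinylogous Mukaiyama–Michael addition in which the γ-carbon of the dienolate attacks the unhindered exocyclic C11 (C11–C12 bond), the 13E enoate should arise from the s-trans dienolate, and acid hydrolysis of 19 under equilibrating conditions places the C9 chain equatorial (H-9 axial, anti to the C10 methyl; 9S).

Step 14
Reactants: 20 keto enoate
Product: 22 enol triflate methyl (13E)-8-(trifluoromethylsulfonyloxy)-17-nor-ent-labda-7,13-dien-15-oate, via lithium enolate 21 (not isolated)
Conditions: LiN(i-Pr)2 (1.05 equiv), THF, −78 °C; then N-(5-chloro-2-pyridyl)triflimide, −78 °C to −20 °C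
Reagents that add atoms: N-(5-chloropyridin-2-yl)-1,1,1-trifluoro-N-(trifluoromethylsulfonyl)methanesulfonamide, O=S(=O)(N(c1ccc(Cl)cn1)S(=O)(=O)C(F)(F)F)C(F)(F)F
Why: kinetic deprotonation at the C7 methylene (the tertiary C9–H next to the quaternary C10 is far less accessible) and O-triflation should give the 7-ene enol triflate.

Step 15
Reactants: 22 enol triflate
Product: 23 hydroxy ester methyl (13E)-17-hydroxy-ent-labda-7,13-dien-15-oate
Conditions: Bu3SnCH2OH, Pd(PPh3)4 (5 mol %), LiCl, 1,4-dioxane, 100 °C
Reagents that add atoms: (tributylstannyl)methanol, CCCC[Sn](CCCC)(CCCC)CO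
Why: Stille cross-coupling of the alkenyl triflate with the hydroxymethyl stannane installs C17 on the C7=C8 bond.

Step 16
Reactants: 23 hydroxy ester
Product: 24 silyl ether methyl (13E)-17-(tert-butyldimethylsilyloxy)-ent-labda-7,13-dien-15-oate
Conditions: TBSCl, imidazole, DMF, rt
Reagents that add atoms: tert-butyldimethylsilyl chloride, CC(C)(C)[Si](C)(C)Cl
Why: silylation of the primary allylic alcohol keeps the C17 oxygen distinct from the C15 oxygen that is set free next.

Step 17
Reactants: 24 silyl ether
Product: 25 allylic alcohol (13E)-17-(tert-butyldimethylsilyloxy)-ent-labda-7,13-dien-15-ol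
Conditions: i-Bu2AlH (2.5 equiv), CH2Cl2, −78 °C; aq. potassium sodium tartrate
Reagents that add atoms: none
Why: 1,2-reduction of the α,β-unsaturated ester by the aluminium hydride gives the allylic alcohol with the 13E geometry unchanged.

Step 18
Reactants: 26 ω-pentadecalactone (oxacyclohexadecan-2-one)
Product: 27 bromo acid (15-bromopentadecanoic acid)
Conditions: HBr (33% in AcOH), 60 °C
Reagents that add atoms: hydrogen bromide, Br
Why: acid-mediated ring opening of the macrolactone by bromide at the O-alkyl carbon (SN2) gives the ω-bromo acid.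

Step 19
Reactants: 27 bromo acid
Product: 28 bromo alcohol (15-bromopentadecan-1-ol)
Conditions: BH3·THF, THF, 0 °C to rt; then MeOH, H2O
Reagents that add atoms: none
Why: borane reduces the carboxylic acid chemoselectively in the presence of the primary bromide.

Step 20
Reactants: 28 bromo alcohol
Product: 29 bromo silyl ether [(15-bromopentadecyl)oxy](tert-butyl)dimethylsilane
Conditions: TBSCl, imidazole, CH2Cl2, rt
Reagents that add atoms: tert-butyldimethylsilyl chloride, CC(C)(C)[Si](C)(C)Cl
Why: standard silylation protects the future ω-hydroxyl group.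

Step 21
Reactants: 29 bromo silyl ether; 27 bromo acid
Product: 32 TBS-protected acid [30-(tert-butyldimethylsilyloxy)triacontanoic acid], via Grignard reagent 30 (not isolated), via magnesium carboxylate 31 (not isolated)
Conditions: 29, Mg, THF, 45 °C; 27, MeMgCl (1.0 equiv), THF, −20 °C; the two solutions combined with Li2CuCl4 (3 mol %), −10 °C to rt; cold 0.5 M HCl to pH 3
Reagents that add atoms: none
Why: Li2CuCl4-catalysed sp3–sp3 coupling of the primary alkyl Grignard reagent with the primary bromide of the magnesium carboxylate joins the two C15 halves to the C30 chain.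

Step 22
Reactants: 25 allylic alcohol; 32 TBS-protected acid
Product: 33 bis-silyl ester (13E)-17-(tert-butyldimethylsilyloxy)-ent-labda-7,13-dien-15-yl 30-(tert-butyldimethylsilyloxy)triacontanoate
Conditions: EDC·HCl, DMAP, CH2Cl2, rt
Reagents that add atoms: none
Why: carbodiimide (Steglich-type) esterification of the only free hydroxyl group, the primary allylic C15–OH.

Step 23
Reactants: 33 bis-silyl ester
Product: 34 target, (13E)-17-hydroxy-ent-labda-7,13-dien-15-yl 30-hydroxytriacontanoate
Conditions: HF·pyridine, pyridine, THF, 0 °C to rt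
Reagents that add atoms: none
Why: buffered fluoride cleavage of both primary silyl ethers should leave the allylic ester and the two trisubstituted alkenes untouched.

**Compound list**

1 | 2-methylcyclohexane-1,3-dione | CC1C(=O)CCCC1=O | starting material
2 | acrolein | C=CC=O | starting material
3 | 3-(1-methyl-2,6-dioxocyclohexyl)propanal | CC1(CCC=O)C(=O)CCCC1=O | intermediate
4 | (3aR,7aS)-7a-hydroxy-3a-methylhexahydro-1H-indene-1,4(2H)-dione | O=C1CC[C@@]2(C)C(=O)CCC[C@@]12O | intermediate
5 | (R)-3a-methyl-3,3a,5,6-tetrahydro-1H-indene-1,4(2H)-dione | O=C1CC[C@@]2(C)C(=O)CCC=C12 | intermediate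
6 | (R)-4,4-ethylenedioxy-3a-methyl-2,3,3a,4,5,6-hexahydro-1H-inden-1-one | O=C1CC[C@@]2(C)C3(OCCO3)CCC=C12 | intermediate
7 | (3aR)-4,4-ethylenedioxy-3a-methyl-1-(prop-1-en-2-yl)-2,3,3a,4,5,6-hexahydro-1H-inden-1-ol, both C3 epimers | C=C(C)C1(O)CC[C@@]2(C)C3(OCCO3)CCC=C12 | intermediate
8 | (R)-1,1-ethylenedioxy-5,5,8a-trimethyl-1,2,3,7,8,8a-hexahydronaphthalen-6(5H)-one | O=C1CC[C@@]2(C)C3(OCCO3)CCC=C2C1(C)C | intermediate
9 | hydrazone of 8 | NN=C1CC[C@@]2(C)C3(OCCO3)CCC=C2C1(C)C | intermediate
10 | (R)-1,1-ethylenedioxy-5,5,8a-trimethyl-1,2,3,5,6,7,8,8a-octahydronaphthalene | C1CC[C@@]2(C)C3(OCCO3)CCC=C2C1(C)C | intermediate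
11 | (R)-5,5,8a-trimethyl-3,5,6,7,8,8a-hexahydronaphthalen-1(2H)-one | C1CC[C@@]2(C)C(=O)CCC=C2C1(C)C | intermediate
12 | (4aR,8aR)-5,5,8a-trimethyloctahydronaphthalen-1(2H)-one | O=C1CCC[C@@H]2C(C)(C)CCC[C@@]12C | intermediate
13 | (4aR,8aR)-1,1,4a-trimethyl-5-methylidenedecahydronaphthalene | C=C1CCC[C@@H]2C(C)(C)CCC[C@@]12C | intermediate
14 | (4aR,8aR)-5,5,8a-trimethyl-1-methylidenedecahydronaphthalen-2-ol, C8 epimers | C=C1C(O)CC[C@@H]2C(C)(C)CCC[C@@]12C | intermediate
15 | (4aR,8aR)-5,5,8a-trimethyl-1-methylideneoctahydronaphthalen-2(1H)-one | C=C1C(=O)CC[C@@H]2C(C)(C)CCC[C@@]12C | intermediate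
16 | methyl 3-methylbut-2-enoate | COC(=O)C=C(C)C | starting material
17 | lithium dienolate of 16 | C=C(C)C=C(OC)O[Li] | intermediate
18 | 1-methoxy-3-methyl-1-(trimethylsilyloxy)buta-1,3-diene | C=C(C)C=C(OC)O[Si](C)(C)C | intermediate
19 | trimethylsilyl enol ether (C8–O, 8-ene) of 20 | C/C(=C\C(=O)OC)CCC1=C(O[Si](C)(C)C)CC[C@@H]2C(C)(C)CCC[C@@]12C | intermediate
20 | methyl (13E)-8-oxo-17-nor-ent-labd-13-en-15-oate, (5R,9S,10R) | C/C(=C\C(=O)OC)CC[C@@H]1C(=O)CC[C@@H]2C(C)(C)CCC[C@@]12C | intermediate
21 | lithium 7-en-8-olate of 20 | C/C(=C\C(=O)OC)CC[C@@H]1C(O[Li])=CC[C@@H]2C(C)(C)CCC[C@@]12C | intermediate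
22 | methyl (13E)-8-(trifluoromethylsulfonyloxy)-17-nor-ent-labda-7,13-dien-15-oate | C/C(=C\C(=O)OC)CC[C@@H]1C(OS(=O)(=O)C(F)(F)F)=CC[C@@H]2C(C)(C)CCC[C@@]12C | intermediate
23 | methyl (13E)-17-hydroxy-ent-labda-7,13-dien-15-oate | C/C(=C\C(=O)OC)CC[C@@H]1C(CO)=CC[C@@H]2C(C)(C)CCC[C@@]12C | intermediate
24 | methyl (13E)-17-(tert-butyldimethylsilyloxy)-ent-labda-7,13-dien-15-oate | C/C(=C\C(=O)OC)CC[C@@H]1C(CO[Si](C)(C)C(C)(C)C)=CC[C@@H]2C(C)(C)CCC[C@@]12C | intermediate
25 | (13E)-17-(tert-butyldimethylsilyloxy)-ent-labda-7,13-dien-15-ol | C/C(=C\CO)CC[C@@H]1C(CO[Si](C)(C)C(C)(C)C)=CC[C@@H]2C(C)(C)CCC[C@@]12C | intermediate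
26 | ω-pentadecalactone (oxacyclohexadecan-2-one) | O=C1CCCCCCCCCCCCCCO1 | starting material
27 | 15-bromopentadecanoic acid | OC(=O)CCCCCCCCCCCCCCBr | intermediate
28 | 15-bromopentadecan-1-ol | OCCCCCCCCCCCCCCCBr | intermediate
29 | [(15-bromopentadecyl)oxy](tert-butyl)dimethylsilane | CC(C)(C)[Si](C)(C)OCCCCCCCCCCCCCCCBr | intermediate
30 | [15-(tert-butyldimethylsilyloxy)pentadecyl]magnesium bromide | CC(C)(C)[Si](C)(C)OCCCCCCCCCCCCCCC[Mg]Br | intermediate
31 | chloromagnesium 15-bromopentadecanoate | BrCCCCCCCCCCCCCCC(=O)O[Mg]Cl | intermediate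
32 | 30-(tert-butyldimethylsilyloxy)triacontanoic acid | OC(=O)CCCCCCCCCCCCCCCCCCCCCCCCCCCCCO[Si](C)(C)C(C)(C)C | intermediate
33 | (13E)-17-(tert-butyldimethylsilyloxy)-ent-labda-7,13-dien-15-yl 30-(tert-butyldimethylsilyloxy)triacontanoate | C/C(=C\COC(=O)CCCCCCCCCCCCCCCCCCCCCCCCCCCCCO[Si](C)(C)C(C)(C)C)CC[C@@H]1C(CO[Si](C)(C)C(C)(C)C)=CC[C@@H]2C(C)(C)CCC[C@@]12C | intermediate
34 | (13E)-17-hydroxy-ent-labda-7,13-dien-15-yl 30-hydroxytriacontanoate, (5R,9S,10R) | C/C(=C\COC(=O)CCCCCCCCCCCCCCCCCCCCCCCCCCCCCO)CC[C@@H]1C(CO)=CC[C@@H]2C(C)(C)CCC[C@@]12C | target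

**Step count**

Total: 23 steps. Longest linear sequence: 18 steps (steps 1–11, 13–17, 22, 23). Step 12 and steps 18–21 are side branches.

**Steps most likely to fail, with fallbacks**

Step 6. Hydrogen-atom transfer may not discriminate between the two alkenes, or the tertiary radical may be reduced or trapped by the hydroxyl group before it rearranges. In that case the cation would be generated from a carbon–selenium bond. Ketal enone 6 is treated with 2-lithio-2-(methylseleno)propane (from 2,2-bis(methylseleno)propane and n-BuLi, THF, −78 °C) to give the β-hydroxy selenide F1. AgBF4 in CH2Cl2 at 0 °C then ionises the C–Se bond, and the same alkenyl 1,2-shift with ring enlargement should deliver 8, where the route is rejoined.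

Step 13. The dienolate may react at its α-carbon, give poor E/Z control, or close stepwise to a [4+2] adduct. In that case the chain would be built by two separate C–C bond formations. Enone 15 undergoes Mukaiyama–Michael addition of 2-(trimethylsilyloxy)propene (TiCl4, CH2Cl2, −78 °C) to give the 8,13-diketone F2. Its unhindered methyl ketone alone should react in a Horner–Wadsworth–Emmons olefination with trimethyl phosphonoacetate (NaH, THF); the 13E enoate, separated from its Z isomer, is 20.

Step 14. The amide base may also deprotonate the γ-positions of the enoate, or regiocontrol of enolisation may be lost. In that case C17 would be introduced without an enolate. Wittig methylenation of 20 (Ph3PCH3Br, KOtBu, toluene) gives the 8(17)-ene, methyl ent-copalate F3. m-CPBA should epoxidise only the electron-rich exocyclic alkene, the enoate alkene being electron-poor, to give the 8,17-epoxide F4. Diethylaluminium 2,2,6,6-tetramethylpiperidide (toluene, 0 °C) then removes the less hindered C7 proton and opens the epoxide to the allylic alcohol 23, where the route is rejoined.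

**Further compounds**

F1 | step 6 | (3aR)-4,4-ethylenedioxy-3a-methyl-1-[2-(methylseleno)propan-2-yl]-2,3,3a,4,5,6-hexahydro-1H-inden-1-ol | C[Se]C(C)(C)C1(O)CC[C@@]2(C)C3(OCCO3)CCC=C12
F2 | step 13 | (1S,4aR,8aR)-5,5,8a-trimethyl-1-(3-oxobutyl)octahydronaphthalen-2(1H)-one | CC(=O)CC[C@@H]1C(=O)CC[C@@H]2C(C)(C)CCC[C@@]12C
F3 | step 14 | methyl (13E)-ent-labda-8(17),13-dien-15-oate (methyl ent-copalate) | C/C(=C\C(=O)OC)CC[C@@H]1C(=C)CC[C@@H]2C(C)(C)CCC[C@@]12C
F4 | step 14 | methyl (13E)-8,17-epoxy-ent-labd-13-en-15-oate, C8 epimers | C/C(=C\C(=O)OC)CC[C@@H]1C2(CO2)CC[C@@H]3C(C)(C)CCC[C@@]13C
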